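The plan makes ring A and the lactam last, from a furan and an alkyne. In the target the C4 oxygen lies next to C3a, and C3a is bonded to the quaternary spiro carbon C3. This pattern results when an ethynyl group and a 2-furoyl amide nitrogen share one carbon and undergo a gold-catalysed furan–yne phenol synthesis. That single isomerisation forms C3a–C7a and C4–C5, moves the furan oxygen to C4 and closes both rings without touching C3. The precursor is a 2-ethynyl-2-(N-alkyl-2-furamido)-2H-naphtho[1,8-bc]furan. It is obtained by asymmetric copper-catalysed alkynylation of an N-furoylated peri-imidate built on a Stobbe-derived naphthalene.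

Key step: step 11

**Remarks**

- **Numbering:** spiro compounds carry isoindolin-1-one labels: C1 carbonyl, N2, C3 spiro carbon, C3a, C4–C7, C7a. Ring A is C3a–C7a. Primed numbers belong to the 2H-naphtho[1,8-bc]furan half.
- **Assumption:** the sense of induction of the PyBox–copper catalyst on this new cation cannot be predicted. The ligand antipode that gives the drawn configuration is to be fixed by X-ray or ECD assignment of the silylalkyne, and the route is written for that antipode.
- **Descriptors:** the CIP label at C3 changes along the route (S for the silylalkyne, R for the terminal alkyne and the phenol, S for the methyl ether and the target). Only the substituent priorities change; the spatial arrangement stays the same.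
- **Protecting groups:** both hydroxyls travel as benzyl ethers, and the side-chain ether comes with a commercial amine.
  - A silyl ether could be lost under Lewis-acidic gold. A free primary alcohol would then add to the alkyne or exchange into the N,O-ketal as an oxazolidine.
  - One neutral hydrogenolysis removes both benzyl groups.
- **Gold catalyst:** a monovalent NHC–gold cation replaces AuCl3. Trivalent gold chloride is oxophilic enough to ionise propargylic C–O bonds, which would racemise C3. IPr = 1,3-bis(2,6-diisopropylphenyl)imidazol-2-ylidene.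

**Route**

Step 1
Reactants: 1 4-(benzyloxy)benzaldehyde; 2 dimethyl succinate
Product: 3 (E)-4-[4-(benzyloxy)phenyl]-3-(methoxycarbonyl)but-3-enoic acid
Conditions: KOtBu (1.2 equiv), t-BuOH, 50 °C → reflux; then 1 M HCl
Reagents that add atoms: none
Why: Stobbe condensation: the succinate enolate adds to the non-enolisable aldehyde, the aldolate lactonises, and irreversible E1cB opening of the paraconate should give mainly the (E)-half-ester, in which the aryl ring is cis to CH2CO2H as the next ring closure requires.

Step 2
Reactants: 3 (E)-4-[4-(benzyloxy)phenyl]-3-(methoxycarbonyl)but-3-enoic acid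
Product: 4 methyl 4-acetoxy-6-(benzyloxy)-2-naphthoate
Conditions: Ac2O, NaOAc, reflux
Reagents that add atoms: acetic anhydride, CC(=O)OC(C)=O
Why: Classical Stobbe naphthol cyclisation (mixed anhydride, intramolecular Friedel–Crafts acylation, enolisation, O-acetylation): the two ortho carbons of the para-substituted ring are equivalent, so only the 4,6-dioxygenated 2-naphthoate can form.

Step 3
Reactants: 4 methyl 4-acetoxy-6-(benzyloxy)-2-naphthoate
Product: 5 methyl 4-acetoxy-6-(benzyloxy)-5-bromo-2-naphthoate
Conditions: NBS (1.05 equiv), MeCN, 0 °C → rt, dark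
Reagents that add atoms: N-bromosuccinimide, O=C1CCC(=O)N1Br
Why: Electrophilic aromatic bromination: C5 is the alpha carbon ortho to the benzyloxy donor (the C1-type site of a 2-alkoxynaphthalene) while the other ring is deactivated by ester and acetate, so ionic NBS bromination should go there in spite of the peri acetate.

Step 4
Reactants: 5 methyl 4-acetoxy-6-(benzyloxy)-5-bromo-2-naphthoate
Product: 6 7-(benzyloxy)-8-bromo-3-(hydroxymethyl)naphthalen-1-ol
Conditions: LiAlH4 (3 equiv), THF, 0 °C; aq. Rochelle salt
Reagents that add atoms: none
Why: Hydride reduction of esters: LiAlH4 takes the methyl ester to the primary alcohol and removes the acetate in the same operation, and the aryl bromide and benzyl ether are inert at 0 °C.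

Step 5
Reactants: 6 7-(benzyloxy)-8-bromo-3-(hydroxymethyl)naphthalen-1-ol
Product: 8 7-(benzyloxy)-8-bromo-3-methylnaphthalen-1-ol, via benzylic chloride 7 (not isolated)
Conditions: SOCl2 (1.2 equiv), CH2Cl2, 0 °C, concentrate; residue added to LiEt3BH (3 equiv), THF, 0 °C
Reagents that add atoms: thionyl chloride, O=S(Cl)Cl (chlorine in intermediate 7 only)
Why: Chlorodehydroxylation followed by SN2 hydride displacement: only the benzylic alcohol reacts irreversibly with SOCl2, and inverse addition to excess LiEt3BH should reduce the primary chloride faster than the naphtholate can alkylate it, leaving the aryl bromide untouched.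

Step 6
Reactants: 8 7-(benzyloxy)-8-bromo-3-methylnaphthalen-1-ol
Product: 11 3-(benzyloxy)-7-methyl-2H-naphtho[1,8-bc]furan-2-one, via dilithio naphtholate 9 (not isolated), via hydroxy acid 10 (not isolated)
Conditions: n-BuLi (2.2 equiv), THF, −78 °C; CO2 (g), −78 °C → rt; 1 M HCl; then p-TsOH·H2O (5 mol %), toluene, 80 °C
Reagents that add atoms: carbon dioxide, O=C=O; n-butyllithium, [Li]CCCC (lithium in intermediate 9 only)
Why: Bromine–lithium exchange and carboxylation: after O-deprotonation the exchange at −78 °C outruns deprotonation of the benzyl ether, CO2 traps the aryllithium, and the peri hydroxy acid should lactonise readily under acid catalysis because the two groups are held together.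

Step 7
Reactants: 11 3-(benzyloxy)-7-methyl-2H-naphtho[1,8-bc]furan-2-one; 12 2-(benzyloxy)ethan-1-amine
Product: 13 2-(benzyloxy)-N-[2-(benzyloxy)ethyl]-8-hydroxy-6-methyl-1-naphthamide
Conditions: 12 (1.2 equiv), THF, 40 °C
Reagents that add atoms: none
Why: Aminolysis of an activated ester: the strained peri-lactone is an aryl ester whose opening releases ring strain, so a primary amine should open it without a promoter.

Step 8
Reactants: 13 2-(benzyloxy)-N-[2-(benzyloxy)ethyl]-8-hydroxy-6-methyl-1-naphthamide
Product: 14 3-(benzyloxy)-N-[2-(benzyloxy)ethyl]-7-methyl-2H-naphtho[1,8-bc]furan-2-imine (cyclic imidate, C=N geometry not defined)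
Conditions: Tf2O (1.1 equiv), 2-fluoropyridine (1.2 equiv), CH2Cl2, −78 → 0 °C; then Et3N (3 equiv); quick filtration through basic alumina, used at once
Reagents that add atoms: none
Why: Electrophilic amide activation: Tf2O and 2-fluoropyridine convert the secondary amide into an imidoyl triflate or nitrilium ion, which the peri hydroxyl captures in a 5-exo closure, the intramolecular version of imidate synthesis from activated amides and oxygen nucleophiles.

Step 9
Reactants: 14 cyclic imidate; 15 2-furoyl chloride; 16 trimethylsilylacetylene
Product: 18 (S)-N-[2-(benzyloxy)ethyl]-N-{3-(benzyloxy)-7-methyl-2-[(trimethylsilyl)ethynyl]-2H-naphtho[1,8-bc]furan-2-yl}furan-2-carboxamide, via N-furoyl imidatium chloride 17 (not isolated)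
Conditions: 15 (1.1 equiv), CH2Cl2, 0 °C, 1 h; then 16 (2 equiv), [Cu(MeCN)4]PF6 (10 mol %), 2,6-bis(4-phenyl-4,5-dihydrooxazol-2-yl)pyridine (Ph-PyBox, 12 mol %, antipode chosen to give (S)-18), iPr2NEt (1.5 equiv), −20 °C; recrystallise to raise the ee if needed
Reagents that add atoms: none
Why: Proposed new method: N-acylation turns the imidate into the flat N-acyl imidatium ion 17, whose C3 is open to attack perpendicular to the naphthofuran plane by a PyBox-bound monovalent copper acetylide formed with iPr2NEt, so the new stereocentre is set by catalyst control (the ligand blocks one enantiotopic face); the closest known reaction types are the copper-catalysed coupling of imines, acid chlorides and terminal alkynes to propargyl amides and the copper/PyBox alkynylation of cyclic oxocarbenium ions to tetrasubstituted centres, neither of which has been shown on an imidate.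

Step 10
Reactants: 18 (S)-silylalkyne
Product: 19 (R)-N-[2-(benzyloxy)ethyl]-N-[3-(benzyloxy)-2-ethynyl-7-methyl-2H-naphtho[1,8-bc]furan-2-yl]furan-2-carboxamide
Conditions: K2CO3 (0.2 equiv), MeOH–THF, 0 °C
Reagents that add atoms: none
Why: Base-catalysed protodesilylation of an alkynylsilane: methoxide attacks silicon only, and the hindered tertiary amide, the N,O-ketal and the stereocentre should not be affected at 0 °C.

Step 11
Reactants: 19 (R)-ethynyl furamide
Product: 20 (R)-3'-(benzyloxy)-2-[2-(benzyloxy)ethyl]-4-hydroxy-7'-methylspiro[isoindoline-3,2'-naphtho[1,8-bc]furan]-1-one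
Conditions: (IPr)AuNTf2 (5 mol %), 2,6-di-tert-butylpyridine (10 mol %), 4 Å MS, ClCH2CH2Cl (0.02 M), 25 → 60 °C
Reagents that add atoms: none
Why: Proposed new method: the gold cation binds the terminal alkyne and the furan C2=C3 bond attacks its internal carbon in a 5-exo-dig closure (C3a–C7a, lactam ring) to give a cyclopropyl gold carbenoid, which opens with scission of the furan C2–O bond to an enal-conjugated carbenoid. The aldehyde oxygen adds to the carbenoid carbon C4, the resulting oxepine closes by 6π electrocyclisation to the C4–C5 arene oxide (ring A), and the oxide opens to the C4 phenol. The closest known reaction type is the Hashmi gold furan–yne phenol synthesis of N-propargyl furfurylamines to isoindolin-4-ols; new here is the carbonyl in the tether, which makes the furan a weaker nucleophile, hence the long-lived, strongly electrophilic NHC–gold cation and mild heating. The fully substituted C3 compresses the reacting ends (gem-disubstituent effect) and the tertiary amide has no N–H, so attack of the amide oxygen on the alkyne cannot end in an oxazole and stays a reversible dead end under dry conditions. The selectivity needed is cleavage of the C5–O bond of the arene oxide, and the substrate secures it because the resulting charge rests on C5, C7 and the alkyl-bearing C3a, whereas C4–O cleavage would put it on C7a next to the lactam carbonyl. No stereocentre is formed and no bond at C3 is made or broken, and the hindered base and the absence of trivalent gold chloride guard against ionisation of the propargylic C3–O bond, so the configuration from step 9 should persist.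

Step 12
Reactants: 20 (R)-spiro lactam phenol
Product: 21 (S)-3'-(benzyloxy)-2-[2-(benzyloxy)ethyl]-4-methoxy-7'-methylspiro[isoindoline-3,2'-naphtho[1,8-bc]furan]-1-one
Conditions: MeI (1.5 equiv), K2CO3 (1.5 equiv), DMF, rt
Reagents that add atoms: iodomethane, CI
Why: Williamson ether synthesis: the C4 phenol is the only acidic site, and mild carbonate base at room temperature should not open the N,O-ketal.

Step 13
Reactants: 21 (S)-bis(benzyl ether)
Product: 22 (S)-3'-hydroxy-2-(2-hydroxyethyl)-4-methoxy-7'-methylspiro[isoindoline-3,2'-naphtho[1,8-bc]furan]-1-one (target)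
Conditions: H2 (1 atm), Pd/C (10 wt %), EtOAc–EtOH, rt
Reagents that add atoms: none
Why: Catalytic hydrogenolysis of benzyl ethers: both O-benzyl groups are cleaved under neutral conditions, whereas the C3–O bond is fully substituted, lies in the naphthalene plane and is shielded by the orthogonal spiro halves, so it should survive, and the hydroxyethyl N,O-ketal is never exposed to acid.

**Compound list**

1 | 4-(benzyloxy)benzaldehyde | O=Cc1ccc(OCc2ccccc2)cc1 | starting material
2 | dimethyl succinate | COC(=O)CCC(=O)OC | starting material
3 | (E)-4-[4-(benzyloxy)phenyl]-3-(methoxycarbonyl)but-3-enoic acid | OC(=O)C/C(=C\c1ccc(OCc2ccccc2)cc1)C(=O)OC | intermediate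
4 | methyl 4-acetoxy-6-(benzyloxy)-2-naphthoate | COC(=O)c1cc(OC(C)=O)c2cc(OCc3ccccc3)ccc2c1 | intermediate
5 | methyl 4-acetoxy-6-(benzyloxy)-5-bromo-2-naphthoate | COC(=O)c1cc(OC(C)=O)c2c(Br)c(OCc3ccccc3)ccc2c1 | intermediate
6 | 7-(benzyloxy)-8-bromo-3-(hydroxymethyl)naphthalen-1-ol | OCc1cc(O)c2c(Br)c(OCc3ccccc3)ccc2c1 | intermediate
7 | 7-(benzyloxy)-8-bromo-3-(chloromethyl)naphthalen-1-ol | ClCc1cc(O)c2c(Br)c(OCc3ccccc3)ccc2c1 | intermediate
8 | 7-(benzyloxy)-8-bromo-3-methylnaphthalen-1-ol | Cc1cc(O)c2c(Br)c(OCc3ccccc3)ccc2c1 | intermediate
9 | lithium 7-(benzyloxy)-8-lithio-3-methylnaphthalen-1-olate | Cc1cc(O[Li])c2c([Li])c(OCc3ccccc3)ccc2c1 | intermediate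
10 | 2-(benzyloxy)-8-hydroxy-6-methyl-1-naphthoic acid | Cc1cc(O)c2c(C(=O)O)c(OCc3ccccc3)ccc2c1 | intermediate
11 | 3-(benzyloxy)-7-methyl-2H-naphtho[1,8-bc]furan-2-one | O=C1Oc2cc(C)cc3ccc(OCc4ccccc4)c1c23 | intermediate
12 | 2-(benzyloxy)ethan-1-amine | NCCOCc1ccccc1 | starting material
13 | 2-(benzyloxy)-N-[2-(benzyloxy)ethyl]-8-hydroxy-6-methyl-1-naphthamide | Cc1cc(O)c2c(C(=O)NCCOCc3ccccc3)c(OCc3ccccc3)ccc2c1 | intermediate
14 | 3-(benzyloxy)-N-[2-(benzyloxy)ethyl]-7-methyl-2H-naphtho[1,8-bc]furan-2-imine | O(Cc1ccccc1)CCN=C1Oc2cc(C)cc3ccc(OCc4ccccc4)c1c23 | intermediate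
15 | 2-furoyl chloride | O=C(Cl)c1ccco1 | starting material
16 | trimethylsilylacetylene | C#C[Si](C)(C)C | starting material
17 | N-[2-(benzyloxy)ethyl]-N-(2-furoyl)-3-(benzyloxy)-7-methyl-2H-naphtho[1,8-bc]furan-2-iminium chloride | [Cl-].O=C(c1ccco1)[N+](CCOCc1ccccc1)=C1Oc2cc(C)cc3ccc(OCc4ccccc4)c1c23 | intermediate
18 | (S)-N-[2-(benzyloxy)ethyl]-N-{3-(benzyloxy)-7-methyl-2-[(trimethylsilyl)ethynyl]-2H-naphtho[1,8-bc]furan-2-yl}furan-2-carboxamide | C[Si](C)(C)C#C[C@]1(Oc2cc(C)cc3ccc(OCc4ccccc4)c1c23)N(CCOCc1ccccc1)C(=O)c1ccco1 | intermediate
19 | (R)-N-[2-(benzyloxy)ethyl]-N-[3-(benzyloxy)-2-ethynyl-7-methyl-2H-naphtho[1,8-bc]furan-2-yl]furan-2-carboxamide | C#C[C@]1(Oc2cc(C)cc3ccc(OCc4ccccc4)c1c23)N(CCOCc1ccccc1)C(=O)c1ccco1 | intermediate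
20 | (R)-3'-(benzyloxy)-2-[2-(benzyloxy)ethyl]-4-hydroxy-7'-methylspiro[isoindoline-3,2'-naphtho[1,8-bc]furan]-1-one | Oc1cccc2c1[C@]1(Oc3cc(C)cc4ccc(OCc5ccccc5)c1c34)N(CCOCc1ccccc1)C2=O | intermediate
21 | (S)-3'-(benzyloxy)-2-[2-(benzyloxy)ethyl]-4-methoxy-7'-methylspiro[isoindoline-3,2'-naphtho[1,8-bc]furan]-1-one | COc1cccc2c1[C@]1(Oc3cc(C)cc4ccc(OCc5ccccc5)c1c34)N(CCOCc1ccccc1)C2=O | intermediate
22 | (S)-3'-hydroxy-2-(2-hydroxyethyl)-4-methoxy-7'-methylspiro[isoindoline-3,2'-naphtho[1,8-bc]furan]-1-one | COc1cccc2c1[C@]1(Oc3cc(C)cc4ccc(O)c1c34)N(CCO)C2=O | target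

Total step count: 13. Longest linear sequence: 13 steps (from 1 to 22).

**Steps most likely to fail**

First, step 11.
- **What may go wrong:** the acyl group lowers the nucleophilicity of the furan, so attack on the gold-bound alkyne may be too slow. Catalyst decay, hydration of the alkyne through amide-oxygen participation, or acid-promoted ionisation of the C3–O bond with erosion of enantiopurity could then take over.
- **Fallback:** it uses known chemistry, sets out from 8 and comes back at 21, and brings ring A in ready-made.
  - Commercial 3-methoxyphthalic anhydride is condensed with 12 in hot acetic acid to 2-[2-(benzyloxy)ethyl]-4-methoxyisoindoline-1,3-dione F1.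
  - The dilithio species 9, generated from 8 as in step 6, is added to F1 at −78 °C. Aryllithium addition to a phthalimide should occur mainly at the carbonyl flanked by the chelating methoxy group and give the 3-aryl-3-hydroxyisoindolinone F2.
  - Catalytic camphorsulfonic acid in CH2Cl2 ionises F2 to the N-acyliminium ion, which the peri hydroxyl closes to the racemic spiro lactam F3.
  - Preparative SFC on an immobilised amylose carbamate phase then provides 21, and step 13 follows.

Second, step 9.
- **What may go wrong:** N-acylation of the hindered imidate may be slow, the furoyl group may be transferred to the acetylide, or the copper acetylide may show poor facial selectivity towards the flat cation.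
- **Fallback:** it sets out from 14, comes back at 18, and gives up catalyst control.
  - 14 is acylated with 15 as before, and the salt 17 is treated at −78 °C with (trimethylsilyl)ethynylmagnesium bromide. This is a stoichiometric Grignard addition of the kind long used on N-acylpyridinium and N-alkyl oxazolinium salts. It should give the racemic silylalkyne F4.
  - Preparative chiral SFC of F4 delivers 18.

Third, step 8.
- **What may go wrong:** the naphthol may be O-triflated, the side-chain ether oxygen may capture the activated amide with loss of benzyl (oxazoline formation), or the imidate may hydrolyse during isolation.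
- **Fallback:** it sets out from 13, comes back at 14, and activates through sulfur.
  - Lawesson's reagent (toluene, 90 °C) converts 13 into the thioamide F5.
  - MeI alkylates only the soft sulfur to give the S-methyl thioimidate F6.
  - Et3N then frees the naphtholate, which displaces methanethiolate by addition–elimination to give 14. These conditions are too mild for the ether to take part.

**Further compounds**

F1 | step 11 | 2-[2-(benzyloxy)ethyl]-4-methoxyisoindoline-1,3-dione | COc1cccc2c1C(=O)N(CCOCc1ccccc1)C2=O
F2 | step 11 | rac-3-[2-(benzyloxy)-8-hydroxy-6-methylnaphthalen-1-yl]-2-[2-(benzyloxy)ethyl]-3-hydroxy-4-methoxyisoindolin-1-one | COc1cccc2c1C(O)(c1c(OCc3ccccc3)ccc3cc(C)cc(O)c13)N(CCOCc1ccccc1)C2=O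
F3 | step 11 | rac-3'-(benzyloxy)-2-[2-(benzyloxy)ethyl]-4-methoxy-7'-methylspiro[isoindoline-3,2'-naphtho[1,8-bc]furan]-1-one | COc1cccc2c1C1(Oc3cc(C)cc4ccc(OCc5ccccc5)c1c34)N(CCOCc1ccccc1)C2=O
F4 | step 9 | rac-N-[2-(benzyloxy)ethyl]-N-{3-(benzyloxy)-7-methyl-2-[(trimethylsilyl)ethynyl]-2H-naphtho[1,8-bc]furan-2-yl}furan-2-carboxamide | C[Si](C)(C)C#CC1(Oc2cc(C)cc3ccc(OCc4ccccc4)c1c23)N(CCOCc1ccccc1)C(=O)c1ccco1
F5 | step 8 | 2-(benzyloxy)-N-[2-(benzyloxy)ethyl]-8-hydroxy-6-methylnaphthalene-1-carbothioamide | Cc1cc(O)c2c(C(=S)NCCOCc3ccccc3)c(OCc3ccccc3)ccc2c1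
F6 | step 8 | methyl 2-(benzyloxy)-N-[2-(benzyloxy)ethyl]-8-hydroxy-6-methylnaphthalene-1-carbimidothioate | Cc1cc(O)c2c(C(SC)=NCCOCc3ccccc3)c(OCc3ccccc3)ccc2c1
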